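**Strategy.** Ring A is disconnected as a Diels–Alder retron (labdane numbering). The C1–C10 and C4–C5 bonds form together when 4-methylpenta-1,3-diene (C1–C4, C4 being the gem-dimethyl carbon) adds across one methyl-bearing double bond of 2,6-dimethyl-1,4-benzoquinone under a chiral oxazaborolidinium catalyst. In one operation this closes ring A, creates the C10 quaternary centre in absolute sense, and delivers ring B as an ene-dione. Its carbonyls are C6 and C9, and its alkene already carries the C8 methyl. Epimerisation at C5, C6 reduction, alkylative 1,3-carbonyl transposition (C9 to C7) and ester installation complete the labdane.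

Key step: step 1

Remark on numbering: labdane numbering is used throughout (decalin C1–C10, gem-dimethyl on C4, angular methyl on C10, side chain C11–C16 on C9). β is the face of the C10 methyl. The target is (5S,6S,7S,10S), i.e. 5α-H, 6β-OAc, 7α-O-isovaleryl, 10β-CH3.

Assumption on the catalyst: the (R)-diphenylprolinol-derived oxazaborolidinium ion is taken, from its α-C–H···O binding model, to give the (4aR,8aS) adduct. If the sense proves opposite, the (S)-catalyst is used and nothing else changes.

**Step 1**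
Reactants: 1 2,6-dimethyl-1,4-benzoquinone; 2 4-methylpenta-1,3-diene
Product: 3 (4aR,8aS)-2,5,5,8a-tetramethyl-4a,5,8,8a-tetrahydronaphthalene-1,4-dione (cis-fused adduct, 5β-H, 10β-CH3)
Conditions: (R)-3,3-diphenyl-1-(2-methylphenyl)tetrahydro-1H,3H-pyrrolo[1,2-c][1,3,2]oxazaborole·HNTf2 (20 mol %), 2 (4 equiv), CH2Cl2, −78 → −20 °C
Reagents that add atoms: none
Why: This is a concerted, asynchronous [4+2] cycloaddition (enantioselective quinone Diels–Alder reaction under chiral oxazaborolidinium Lewis-acid catalysis) in which the diene CH2 terminus bonds to the methyl-bearing quinone carbon (C1–C10, creating the quaternary centre) and the CMe2 terminus bonds to the neighbouring CH carbon (C4–C5). Ring A is closed as a cyclohexene by this two-bond suprafacial cycloaddition, with C2=C3 as a temporary alkene removed in step 7. C10 is set by the catalyst, which should bind the unhindered carbonyl flanked by C–H (the future C6=O) and shield one face of the reacting double bond, while C5 follows as cis through suprafacial addition and is corrected in step 2. The step needs regioselectivity, secured threefold: the coordinated carbonyl makes the methyl-bearing carbon the β-position, the largest HOMO coefficient of the diene lies on its CH2 terminus, and the gem-dimethyl terminus avoids the substituted carbon. The two quinone double bonds are equivalent, the ene-dione product is a weaker dienophile than the quinone, and the angular methyl blocks aromatisation. The (Z)-methyl group of the diene slows the reaction, which is why excess diene and a strongly activating catalyst are used.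

**Step 2**
Reactants: 3 cis-fused adduct
Product: 4 (4aS,8aS)-2,5,5,8a-tetramethyl-4a,5,8,8a-tetrahydronaphthalene-1,4-dione (trans-fused, 5α-H)
Conditions: 1,8-diazabicyclo[5.4.0]undec-7-ene (10 mol %), toluene, 23 °C
Reagents that add atoms: none
Why: Base-mediated enolisation toward C5, the only enolisable position (C10 is quaternary), should equilibrate the cis adduct to the trans-fused ene-dione by thermodynamic epimerisation, setting 5α-H.

**Step 3**
Reactants: 4 trans-fused ene-dione
Product: 5 (4R,4aS,8aS)-4-hydroxy-2,5,5,8a-tetramethyl-4a,5,8,8a-tetrahydronaphthalen-1(4H)-one (6β-hydroxy-7-en-9-one)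
Conditions: NaBH4, CeCl3·7H2O, MeOH–CH2Cl2, −78 °C
Reagents that add atoms: none
Why: Luche 1,2-reduction should select the C6 carbonyl (flanked by two CH) over the C9 carbonyl (flanked by quaternary C10 and the C8 methyl), with hydride attacking the α-face because the β-face is blocked by the C10 and C4β methyls, which gives the axial 6β-alcohol.

**Step 4**
Reactants: 5 6β-hydroxy enone; 6 2-(2-bromoethyl)-2-methyl-1,3-dioxolane
Product: 8 (1S,4R,4aS,8aS)-2,5,5,8a-tetramethyl-1-[2-(2-methyl-1,3-dioxolan-2-yl)ethyl]-1,4,4a,5,8,8a-hexahydronaphthalene-1,4-diol (6β,9β-diol), via Grignard reagent 7 (not isolated)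
Conditions: 6, Mg, THF, 25 °C; anhydrous CeCl3, THF, −78 °C; then 5 (reagent 3.5 equiv), −78 → 0 °C; aq. NH4Cl
Reagents that add atoms: none
Why: Cerium-promoted 1,2-addition of the Grignard reagent to the hindered, non-enolisable C9 carbonyl (CeCl3 suppresses conjugate addition at C7) should occur from the α-face anti to the C10 methyl to give the 9β-alcohol, a centre that is erased in step 6, with one equivalent of reagent spent on the 6-hydroxyl.

**Step 5**
Reactants: 8 6β,9β-diol
Product: 9 (1R,4S,4aS,8aS)-4-hydroxy-3,4a,8,8-tetramethyl-4-[2-(2-methyl-1,3-dioxolan-2-yl)ethyl]-1,4,4a,5,8,8a-hexahydronaphthalen-1-yl acetate (6β-acetate of 8)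
Conditions: Ac2O, Et3N, 4-(dimethylamino)pyridine (cat.), CH2Cl2, 0 → 23 °C
Reagents that add atoms: acetic anhydride, CC(=O)OC(C)=O
Why: Nucleophile-catalysed acylation should take the secondary allylic 6β-hydroxyl only, since the neopentyl tertiary 9-hydroxyl is inert under these conditions.

**Step 6**
Reactants: 9 tertiary allylic alcohol
Product: 10 6β-acetoxy-13,13-(ethylenedioxy)-14,15-dinorlabda-2,8-dien-7-one
Conditions: pyridinium chlorochromate C5H5NH[CrO3Cl] (3 equiv), NaOAc, 4 Å molecular sieves, CH2Cl2, 23 °C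
Reagents that add atoms: pyridinium chlorochromate, [O-][Cr](=O)(=O)Cl.c1cc[nH+]cc1
Why: Babler–Dauben oxidative transposition, in which the tertiary allylic chromate ester undergoes a [3,3] shift to C7 and is oxidised there, should move the oxygen from C9 to C7 and the alkene to C8=C9.

**Step 7**
Reactants: 10 dienone
Product: 11 6β-acetoxy-13,13-(ethylenedioxy)-14,15-dinorlabd-8-en-7-one
Conditions: H2 (1 atm), 10 % Pd/C, EtOAc, 23 °C
Reagents that add atoms: none
Why: Heterogeneous hydrogenation should saturate the unhindered cis-disubstituted C2=C3 bond while the tetrasubstituted C8=C9 enone bond stays intact, and no stereocentre is formed.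

**Step 8**
Reactants: 11 enone
Product: 12 6β-acetoxy-13,13-(ethylenedioxy)-14,15-dinorlabd-8-en-7β-ol
Conditions: NaBH4, CeCl3·7H2O, MeOH, −78 → −40 °C; AcOH quench
Reagents that add atoms: none
Why: Luche 1,2-reduction with axial hydride delivery from the α-face, anti to the axial 6β-acetoxy group, should give the pseudo-equatorial 7β-alcohol, and the low temperature limits acetyl migration and C6 epimerisation.

**Step 9**
Reactants: 12 7β-alcohol
Product: 13 6β-acetoxy-13,13-(ethylenedioxy)-14,15-dinorlabd-8-en-7α-yl 3-methylbutanoate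
Conditions: 3-methylbutanoic acid, PPh3, diisopropyl azodicarboxylate, toluene, 0 → 23 °C
Reagents that add atoms: 3-methylbutanoic acid, CC(C)CC(=O)O
Why: Mitsunobu esterification, in which isovalerate displaces the 7β-oxyphosphonium group by SN2 attack from the open α-face, should invert C7 to the required 7α ester, the cis acetate being unable to participate from the rear.

**Step 10**
Reactants: 13 ketal diester
Product: 14 6β-acetoxy-13-oxo-14,15-dinorlabd-8-en-7α-yl 3-methylbutanoate
Conditions: AcOH–H2O–THF (3:1:1), 45 °C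
Reagents that add atoms: water, O
Why: Mild acid-catalysed ketal hydrolysis should free the methyl ketone without ionising the allylic C7 ester.

**Step 11**
Reactants: 14 methyl ketone
Product: 15 allyl (13E)-6β-acetoxy-7α-(3-methylbutanoyloxy)labda-8,13-dien-15-oate
Conditions: allyl diethylphosphonoacetate, NaH, THF, 0 → 40 °C
Reagents that add atoms: allyl diethylphosphonoacetate, C=CCOC(=O)CP(=O)(OCC)OCC
Why: Horner–Wadsworth–Emmons olefination of the methyl ketone should give mainly the E-enoate (ester trans to the larger CH2 chain), with any Z isomer removed by chromatography, and the soft phosphonate anion should leave the two esters untouched.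

**Step 12**
Reactants: 15 allyl ester
Product: 16 (13E)-6β-acetoxy-7α-(3-methylbutanoyloxy)labda-8,13-dien-15-oic acid, (5S,6S,7S,10S)
Conditions: Pd(PPh3)4 (5 mol %), morpholine (5 equiv), THF, 23 °C; dilute aq. citric acid work-up
Reagents that add atoms: none
Why: Allyl transfer to morpholine through a π-allyl complex of zerovalent palladium should free the acid under neutral conditions, the hindered internal allylic isovalerate being far slower to ionise than the terminal allyl ester.

**Compound list**

1 | 2,6-dimethyl-1,4-benzoquinone | CC1=CC(=O)C=C(C)C1=O | starting material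
2 | 4-methylpenta-1,3-diene | C=CC=C(C)C | starting material
3 | (4aR,8aS)-2,5,5,8a-tetramethyl-4a,5,8,8a-tetrahydronaphthalene-1,4-dione | O=C1C=C(C)C(=O)[C@@]2(C)CC=CC(C)(C)[C@@H]12 | intermediate
4 | (4aS,8aS)-2,5,5,8a-tetramethyl-4a,5,8,8a-tetrahydronaphthalene-1,4-dione | O=C1C=C(C)C(=O)[C@@]2(C)CC=CC(C)(C)[C@H]12 | intermediate
5 | (4R,4aS,8aS)-4-hydroxy-2,5,5,8a-tetramethyl-4a,5,8,8a-tetrahydronaphthalen-1(4H)-one | O[C@@H]1C=C(C)C(=O)[C@@]2(C)CC=CC(C)(C)[C@H]12 | intermediate
6 | 2-(2-bromoethyl)-2-methyl-1,3-dioxolane | BrCCC1(C)OCCO1 | starting material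
7 | [2-(2-methyl-1,3-dioxolan-2-yl)ethyl]magnesium bromide | Br[Mg]CCC1(C)OCCO1 | intermediate (not isolated)
8 | (1S,4R,4aS,8aS)-2,5,5,8a-tetramethyl-1-[2-(2-methyl-1,3-dioxolan-2-yl)ethyl]-1,4,4a,5,8,8a-hexahydronaphthalene-1,4-diol | O[C@@H]1C=C(C)[C@@](O)(CCC2(C)OCCO2)[C@@]3(C)CC=CC(C)(C)[C@H]13 | intermediate
9 | (1R,4S,4aS,8aS)-4-hydroxy-3,4a,8,8-tetramethyl-4-[2-(2-methyl-1,3-dioxolan-2-yl)ethyl]-1,4,4a,5,8,8a-hexahydronaphthalen-1-yl acetate | CC(=O)O[C@@H]1C=C(C)[C@@](O)(CCC2(C)OCCO2)[C@@]3(C)CC=CC(C)(C)[C@H]13 | intermediate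
10 | 6β-acetoxy-13,13-(ethylenedioxy)-14,15-dinorlabda-2,8-dien-7-one | CC(=O)O[C@@H]1C(=O)C(C)=C(CCC2(C)OCCO2)[C@@]3(C)CC=CC(C)(C)[C@H]13 | intermediate
11 | 6β-acetoxy-13,13-(ethylenedioxy)-14,15-dinorlabd-8-en-7-one | CC(=O)O[C@@H]1C(=O)C(C)=C(CCC2(C)OCCO2)[C@@]3(C)CCCC(C)(C)[C@H]13 | intermediate
12 | 6β-acetoxy-13,13-(ethylenedioxy)-14,15-dinorlabd-8-en-7β-ol | CC(=O)O[C@@H]1[C@H](O)C(C)=C(CCC2(C)OCCO2)[C@@]3(C)CCCC(C)(C)[C@H]13 | intermediate
13 | 6β-acetoxy-13,13-(ethylenedioxy)-14,15-dinorlabd-8-en-7α-yl 3-methylbutanoate | CC(=O)O[C@@H]1[C@@H](OC(=O)CC(C)C)C(C)=C(CCC2(C)OCCO2)[C@@]3(C)CCCC(C)(C)[C@H]13 | intermediate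
14 | 6β-acetoxy-13-oxo-14,15-dinorlabd-8-en-7α-yl 3-methylbutanoate | CC(=O)O[C@@H]1[C@@H](OC(=O)CC(C)C)C(C)=C(CCC(C)=O)[C@@]2(C)CCCC(C)(C)[C@H]12 | intermediate
15 | allyl (13E)-6β-acetoxy-7α-(3-methylbutanoyloxy)labda-8,13-dien-15-oate | CC(=O)O[C@@H]1[C@@H](OC(=O)CC(C)C)C(C)=C(CC/C(C)=C/C(=O)OCC=C)[C@@]2(C)CCCC(C)(C)[C@H]12 | intermediate
16 | (5S,6S,7S,10S,13E)-6-acetoxy-7-(3-methylbutanoyloxy)labda-8,13-dien-15-oic acid | CC(=O)O[C@@H]1[C@@H](OC(=O)CC(C)C)C(C)=C(CC/C(C)=C/C(=O)O)[C@@]2(C)CCCC(C)(C)[C@H]12 | target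

**Total step count:** 12. **Longest linear sequence:** 12 steps (1 and 2 to 16); fragment 6 enters at step 4.

**Steps most likely to fail, with fallbacks**

Step 1. The (Z)-methyl group of the diene disfavours its s-cis conformer, so cationic oligomerisation of the diene by the Lewis acid may outrun cycloaddition, and facial discrimination on a slow substrate may be modest. The fallback sets out from 1 and uses a far more nucleophilic diene with the same carbon skeleton and the same regiochemical bias. Commercial mesityl oxide is deprotonated at its methyl ketone carbon (LiN(iPr)2, THF, −78 °C) and silylated with iPr3SiOTf to give 4-methyl-2-[(triisopropylsilyl)oxy]penta-1,3-diene F1. Cycloaddition of F1 to 1 under the same oxazaborolidinium catalyst should give the silyl enol ether adduct (4aR,8aS)-2,5,5,8a-tetramethyl-7-[(triisopropylsilyl)oxy]-4a,5,8,8a-tetrahydronaphthalene-1,4-dione F2. Treatment with CsF and PhNTf2 in 1,2-dimethoxyethane converts it into the corresponding C2 enol triflate (labdane numbering) F3. Palladium-catalysed formate reduction (Pd(OAc)2, PPh3, HCO2H, Bu3N, DMF, 60 °C) then replaces the triflate by hydrogen, and the sequence comes back to the route at 3.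

Step 2. Equilibration may stop at a mixture, because the 1,3-diaxial methyl–methyl contact across ring A erodes the usual preference for the trans-fused ene-dione. The fallback replaces thermodynamic control by a kinetic, face-selective protonation and sets out from 3. Silylation (tBuMe2SiOTf, Et3N, CH2Cl2, −78 °C) gives the cross-conjugated silyl dienol ether (8aS)-4-[(tert-butyldimethylsilyl)oxy]-2,5,5,8a-tetramethyl-8,8a-dihydronaphthalen-1(5H)-one F4, in which C5 is trigonal. Fluoride-induced desilylation in the presence of acetic acid (Bu4NF, AcOH, THF, −78 °C) should protonate C5 axially from the α-face, anti to the C10 methyl, and the sequence comes back at 4.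

Step 9. The allylic oxyphosphonium ion may ionise, with participation of the neighbouring acetate (retention or acyl scrambling) or elimination to a diene, and the acetyl group may migrate to the cis 7-hydroxyl before activation. The fallback sets out from 8 and sets C7 by hydroxyl-directed hydride delivery instead of inversion.
- The 6-hydroxyl of 8 is silylated (Et3SiCl, imidazole) to the 6β-triethylsilyl ether of 8, F5.
- Oxidative transposition as in step 6 gives 13,13-(ethylenedioxy)-6β-(triethylsilyloxy)-14,15-dinorlabda-2,8-dien-7-one F6.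
- Hydrogenation as in step 7 gives 13,13-(ethylenedioxy)-6β-(triethylsilyloxy)-14,15-dinorlabd-8-en-7-one F7.
- Desilylation with HF·pyridine frees 13,13-(ethylenedioxy)-6β-hydroxy-14,15-dinorlabd-8-en-7-one F8.
- Evans–Saksena reduction (Me4NBH(OAc)3, AcOH–MeCN, −20 °C) delivers hydride from the face of the 6β-hydroxyl and should give the trans-diaxial 13,13-(ethylenedioxy)-14,15-dinorlabd-8-ene-6β,7α-diol F9.
- The less hindered allylic 7α-hydroxyl is acylated selectively (3-methylbutanoyl chloride, pyridine, −20 °C) to 13,13-(ethylenedioxy)-6β-hydroxy-14,15-dinorlabd-8-en-7α-yl 3-methylbutanoate F10.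
- Forcing acetylation of the axial 6β-hydroxyl (Ac2O, 4-(dimethylamino)pyridine, Et3N, 40 °C) comes back to the route at 13.

**Further compounds**

F1 | step 1 | 4-methyl-2-[(triisopropylsilyl)oxy]penta-1,3-diene | C=C(O[Si](C(C)C)(C(C)C)C(C)C)C=C(C)C
F2 | step 1 | (4aR,8aS)-2,5,5,8a-tetramethyl-7-[(triisopropylsilyl)oxy]-4a,5,8,8a-tetrahydronaphthalene-1,4-dione | O=C1C=C(C)C(=O)[C@@]2(C)CC(O[Si](C(C)C)(C(C)C)C(C)C)=CC(C)(C)[C@@H]12
F3 | step 1 | C2 enol triflate corresponding to F2 (cis-fused ene-dione) | O=C1C=C(C)C(=O)[C@@]2(C)CC(OS(=O)(=O)C(F)(F)F)=CC(C)(C)[C@@H]12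
F4 | step 2 | (8aS)-4-[(tert-butyldimethylsilyl)oxy]-2,5,5,8a-tetramethyl-8,8a-dihydronaphthalen-1(5H)-one | CC(C)(C)[Si](C)(C)OC1=C2C(C)(C)C=CC[C@]2(C)C(=O)C(C)=C1
F5 | step 9 | 6β-triethylsilyl ether of 8 | CC[Si](CC)(CC)O[C@@H]1C=C(C)[C@@](O)(CCC2(C)OCCO2)[C@@]3(C)CC=CC(C)(C)[C@H]13
F6 | step 9 | 13,13-(ethylenedioxy)-6β-(triethylsilyloxy)-14,15-dinorlabda-2,8-dien-7-one | CC[Si](CC)(CC)O[C@@H]1C(=O)C(C)=C(CCC2(C)OCCO2)[C@@]3(C)CC=CC(C)(C)[C@H]13
F7 | step 9 | 13,13-(ethylenedioxy)-6β-(triethylsilyloxy)-14,15-dinorlabd-8-en-7-one | CC[Si](CC)(CC)O[C@@H]1C(=O)C(C)=C(CCC2(C)OCCO2)[C@@]3(C)CCCC(C)(C)[C@H]13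
F8 | step 9 | 13,13-(ethylenedioxy)-6β-hydroxy-14,15-dinorlabd-8-en-7-one | O[C@@H]1C(=O)C(C)=C(CCC2(C)OCCO2)[C@@]3(C)CCCC(C)(C)[C@H]13
F9 | step 9 | 13,13-(ethylenedioxy)-14,15-dinorlabd-8-ene-6β,7α-diol | O[C@@H]1[C@@H](O)C(C)=C(CCC2(C)OCCO2)[C@@]3(C)CCCC(C)(C)[C@H]13
F10 | step 9 | 13,13-(ethylenedioxy)-6β-hydroxy-14,15-dinorlabd-8-en-7α-yl 3-methylbutanoate | O[C@@H]1[C@@H](OC(=O)CC(C)C)C(C)=C(CCC2(C)OCCO2)[C@@]3(C)CCCC(C)(C)[C@H]13
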